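**Plan**

Retrosynthesis: cut O–C15 of the dihydrofuran (alkynol cycloisomerisation), then the C8–OAc bond (1,2-acetoxy shift of a C7 enol acetate epoxide), then C11–C12 together with O–C9 (one radical-polar crossover [3+2] annulation); this leaves dienyl acetate 7 (from (+)-sclareolide, whose lactone carbon is excised as CO2) and iodohydrin 13.
Forward: rings A and B come intact from sclareolide; ring B is taken to the 7-acetoxy-7,9(11)-diene; the tetrahydrofuran ring (O, C9, C11, C12, C13) is closed in the key step; the acetate then moves from O7 to C8; the 2,3-dihydrofuran ring is closed last.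
Enabling feature: the C7 carbonyl of ring B is vinylogous through C8=C9 to the C11 methyl group, so its dienyl acetate C7(OAc)=C8–C9=C11H2 takes a C12 radical at C11, and the 1-acetoxyallyl cation that follows is captured at C9 by the C13 hydroxyl, which returns the C7 enol acetate needed to oxygenate C8.
Stereochemistry: C5 and C10 from sclareolide; C13 from a Sharpless asymmetric epoxidation; C9 by axial C–O bond formation anti to the C10 methyl group; C8 by inversion in the acetoxy shift (acetate trans-diaxial to O9).

Key step: step 9

Remark: labdane numbering is used throughout (target = 8β-acetoxy-9α,13R:15,16-diepoxylabd-14-en-7-one; α is the face opposite the C10 methyl group), and compounds 1, 8 and 9 are taken as purchased.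

**Route**

Step 1
Reactants: 1 (+)-sclareolide
Product: 2 methyl 13,14,15,16-tetranorlabd-8-en-12-oate (tetrasubstituted C8=C9 alkene)
Conditions: H2SO4 (conc.), MeOH, reflux; chromatography on AgNO3-impregnated silica
Reagents that add atoms: methanol CO
Why: Acid opens the lactone at the tertiary C8–O bond, E1 loss of H9 under equilibrating conditions should favour the tetrasubstituted C8=C9 alkene and Fischer esterification caps the acid, the trisubstituted and exocyclic isomers being minor by-products to be removed; C5 and C10 are untouched.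

Step 2
Reactants: 2 methyl 13,14,15,16-tetranorlabd-8-en-12-oate
Product: 3 methyl 7-oxo-13,14,15,16-tetranorlabd-8-en-12-oate
Conditions: CrO3, 3,5-dimethylpyrazole, CH2Cl2, −20 °C
Reagents that add atoms: chromium trioxide O=[Cr](=O)=O
Why: Allylic oxidation with the CrO3–3,5-dimethylpyrazole complex should take place at C7, the only ring methylene allylic to C8=C9, because the other allylic CH2 (C11) is deactivated by the ester and methyl groups are oxidised far more slowly, giving the ring-B enone.

Step 3
Reactants: 3 methyl 7-oxo-13,14,15,16-tetranorlabd-8-en-12-oate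
Product: 5 12,13,14,15,16-pentanorlabd-8-en-7-one (drim-8-en-7-one), via keto acid 4 (not isolated)
Conditions: LiOH, THF/MeOH/H2O, 25 °C; then 2 M HCl to pH 2, 70 °C
Reagents that add atoms: none
Why: Saponification gives acid 4, a vinylogous β-keto acid (carboxyl on the γ-carbon C11 of the C7 enone) that should lose CO2 on warming in acid just as γ-carboxy cyclohexenones do, the dienol ketonising to the conjugated enone with C11 left as a methyl group.

Step 4
Reactants: 5 12,13,14,15,16-pentanorlabd-8-en-7-one
Product: 7 12,13,14,15,16-pentanorlabda-7,9(11)-dien-7-yl acetate, via potassium dienolate 6 (not isolated)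
Conditions: KH, t-BuOH (5 mol %), THF, 25 °C; then Ac2O, −78 to 0 °C
Reagents that add atoms: acetic anhydride CC(=O)OC(C)=O
Why: Because C10 bears no hydrogen the only γ-protons are those of the C11 methyl, so equilibration (proton shuttle t-BuOH) should funnel the ketone into the more delocalised extended dienolate 6, whose hard O-acylation by Ac2O gives the linear s-trans dienyl acetate (thermodynamic dienolate formation and enol acetylation).

Step 5
Reactants: 8 2-bromoprop-2-en-1-ol; 9 ethynyltrimethylsilane
Product: 10 2-methylidene-4-(trimethylsilyl)but-3-yn-1-ol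
Conditions: PdCl2(PPh3)2 (2 mol %), CuI (4 mol %), Et3N, THF, 25 °C
Reagents that add atoms: none
Why: Sonogashira coupling of the vinylic bromide with the terminal alkyne proceeds under mild conditions and tolerates the free hydroxyl, giving the 2-alkynyl allylic alcohol.

Step 6
Reactants: 10 2-methylidene-4-(trimethylsilyl)but-3-yn-1-ol
Product: 11 (R)-{2-[(trimethylsilyl)ethynyl]oxiran-2-yl}methanol
Conditions: Ti(OiPr)4, D-(−)-diisopropyl tartrate, t-BuOOH, 4 Å molecular sieves, CH2Cl2, −20 °C
Reagents that add atoms: tert-butyl hydroperoxide CC(C)(C)OO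
Why: Sharpless asymmetric epoxidation of the 1,1-disubstituted allylic alcohol sets the quaternary carbinol carbon (the future C13) by reagent control, the D-(−)-tartrate complex delivering oxygen to the enantiotopic face that gives the R epoxide, while the silylalkyne is inert to the titanium peroxide.

Step 7
Reactants: 11 (R)-{2-[(trimethylsilyl)ethynyl]oxiran-2-yl}methanol
Product: 12 (S)-tert-butyldimethyl({2-[(trimethylsilyl)ethynyl]oxiran-2-yl}methoxy)silane
Conditions: TBSCl, imidazole, CH2Cl2, 0 °C
Reagents that add atoms: tert-butyldimethylsilyl chloride CC(C)(C)[Si](C)(C)Cl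
Why: Standard silylation of the primary hydroxyl blocks the future C16 oxygen so that only the tertiary hydroxyl can act as nucleophile in the key step; the stereocenter is not involved (the descriptor changes only through the priority rules).

Step 8
Reactants: 12 (S)-tert-butyldimethyl({2-[(trimethylsilyl)ethynyl]oxiran-2-yl}methoxy)silane
Product: 13 (R)-1-[(tert-butyldimethylsilyl)oxy]-2-(iodomethyl)-4-(trimethylsilyl)but-3-yn-2-ol
Conditions: LiI, AcOH, THF, −20 to 0 °C
Reagents that add atoms: lithium iodide [Li+].[I-]
Why: Under buffered conditions iodide opens the 2,2-disubstituted epoxide by SN2 attack at its CH2 group (the future C12), which leaves the tertiary propargylic C–O bond and its configuration untouched and gives the β-iodo alcohol (epoxide to halohydrin opening).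

Step 9
Reactants: 7 12,13,14,15,16-pentanorlabda-7,9(11)-dien-7-yl acetate; 13 (R)-1-[(tert-butyldimethylsilyl)oxy]-2-(iodomethyl)-4-(trimethylsilyl)but-3-yn-2-ol
Product: 17 (13R)-16-[(tert-butyldimethylsilyl)oxy]-9α,13-epoxy-15-(trimethylsilyl)labd-7-en-14-yn-7-yl acetate, via C12 radical 14 (not isolated), via acetoxyallyl radical 15 (not isolated), via acetoxyallyl cation 16 (not isolated)
Conditions: fac-Ir(ppy)3 (2 mol %), 2,6-lutidine, MeCN (degassed), blue LED (450 nm), 25 °C
Reagents that add atoms: none
Why: Proposed new method: excited fac-Ir(ppy)3 should reduce the C–I bond of 13 to the primary C12 radical 14, which adds to the unhindered terminal C11 of the s-trans dienyl acetate 7 to give the 1-acetoxyallyl radical 15 (C7–C8–C9), and the oxidised photocatalyst (tetravalent iridium), or iodine formed from it, should convert 15 into the acetoxy-stabilised allyl cation 16, so that the cycle closes without external oxidant or reductant. The closest known reaction types are the photoredox radical-polar crossover oxyalkylation of styrenes and 1,3-dienes, the iridium-photocatalysed atom-transfer reactions of unactivated alkyl iodides and the Mn(OAc)3-mediated oxidative [3+2] annulation of alkenes to oxygen heterocycles; new here is that the hydroxyl nucleophile rides on the radical partner and that the acceptor is a 1-acyloxydiene. The tetrahydrofuran ring (O, C9, C11, C12, C13) closes by 5-exo-trig attack of the C13 hydroxyl on the C9 terminus of 16, attack at the C7 terminus being excluded because it would give a seven-membered ring, and the C7=C8 enol acetate is regenerated in the same event. The new C9 stereocenter is set by axial attack on the α face anti to the axial C10 methyl group, which is also the more stable arrangement (oxygen axial, C11 equatorial), while C13 is not touched and keeps the configuration set in step 6. The step needs radical addition at C11 only (terminal CH2 against the fully substituted C7), a radical that does not rearrange before it adds (the 1,2-alkynyl shift of 14 is slow, which is why C13 carries an alkyne and not a vinyl group) and a non-basic medium so that 13 does not close back to epoxide 12 (2,6-lutidine only takes up HI).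

Step 10
Reactants: 17 (13R)-16-[(tert-butyldimethylsilyl)oxy]-9α,13-epoxy-15-(trimethylsilyl)labd-7-en-14-yn-7-yl acetate
Product: 18 (13R)-16-[(tert-butyldimethylsilyl)oxy]-7α,8α:9α,13-diepoxy-15-(trimethylsilyl)labd-14-yn-7β-yl acetate
Conditions: dimethyldioxirane, acetone, 0 °C
Reagents that add atoms: dimethyldioxirane CC1(C)OO1
Why: Neutral dimethyldioxirane should epoxidise the electron-rich tetrasubstituted enol acetate much faster than it touches the silylalkyne or the ethers, on the α face anti to the axial C10 methyl group as in the enol acetates of 3-keto-5α-steroids, giving the 7α,8α-epoxide (should the β-epoxide form instead, the acid-catalysed retentive mode of the following rearrangement leads to the same C8 configuration).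

Step 11
Reactants: 18 (13R)-16-[(tert-butyldimethylsilyl)oxy]-7α,8α:9α,13-diepoxy-15-(trimethylsilyl)labd-14-yn-7β-yl acetate
Product: 19 (13R)-16-[(tert-butyldimethylsilyl)oxy]-9α,13-epoxy-7-oxo-15-(trimethylsilyl)labd-14-yn-8β-yl acetate
Conditions: toluene, 110 °C, base-washed glassware
Reagents that add atoms: none
Why: Thermal rearrangement of the enol ester epoxide is an intramolecular 1,2-acyloxy shift in which the acetate carbonyl oxygen opens the epoxide at C8 from the β face (inversion at C8, trans-diaxial opening) while the epoxide oxygen becomes the C7 ketone, so the acetate should end axial (8β) with the methyl group equatorial (8α), the same outcome as in the steroid 2β-acetoxy-3-ketone series where the acetate also ends syn-axial to the angular methyl.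

Step 12
Reactants: 19 (13R)-16-[(tert-butyldimethylsilyl)oxy]-9α,13-epoxy-7-oxo-15-(trimethylsilyl)labd-14-yn-8β-yl acetate
Product: 20 (13R)-9α,13-epoxy-16-hydroxy-7-oxolabd-14-yn-8β-yl acetate
Conditions: Bu4NF, AcOH, THF, 0 to 25 °C
Reagents that add atoms: none
Why: Acetic acid-buffered fluoride cleaves both the alkynyl C–Si bond and the primary silyl ether in one operation, while the tertiary α-keto acetate (no enolisable position at C8) survives the near-neutral medium (fluoride desilylation).

Step 13
Reactants: 20 (13R)-9α,13-epoxy-16-hydroxy-7-oxolabd-14-yn-8β-yl acetate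
Product: 21 (13R)-9α,13:15,16-diepoxy-7-oxolabd-14-en-8β-yl acetate (target)
Conditions: Mo(CO)6 (30 mol %), Et3N, Et2O, hν (350 nm), then 20, 25 °C; chromatography on Et3N-deactivated silica
Reagents that add atoms: none
Why: Molybdenum pentacarbonyl-catalysed endo-cycloisomerisation of the 3-butyn-1-ol unit (terminal alkyne to metal vinylidene, anti-Markovnikov attack of the C16 hydroxyl at C15, protonolysis) closes the 2,3-dihydrofuran under basic, non-acidic conditions as the acid-labile allylic spiro ether requires, without touching any stereocenter.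

**Compound list**

1 | (+)-sclareolide | O=C1O[C@]2(C)CC[C@H]3C(C)(C)CCC[C@]3(C)[C@H]2C1 | starting material
2 | methyl 13,14,15,16-tetranorlabd-8-en-12-oate | COC(=O)CC1=C(C)CC[C@H]2C(C)(C)CCC[C@]12C | intermediate
3 | methyl 7-oxo-13,14,15,16-tetranorlabd-8-en-12-oate | COC(=O)CC1=C(C)C(=O)C[C@H]2C(C)(C)CCC[C@]12C | intermediate
4 | 7-oxo-13,14,15,16-tetranorlabd-8-en-12-oic acid (not isolated) | OC(=O)CC1=C(C)C(=O)C[C@H]2C(C)(C)CCC[C@]12C | intermediate
5 | 12,13,14,15,16-pentanorlabd-8-en-7-one (drim-8-en-7-one) | CC1=C(C)C(=O)C[C@H]2C(C)(C)CCC[C@]12C | intermediate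
6 | potassium 12,13,14,15,16-pentanorlabda-7,9(11)-dien-7-olate (not isolated) | C=C1C(C)=C([O-])C[C@H]2C(C)(C)CCC[C@]12C.[K+] | intermediate
7 | 12,13,14,15,16-pentanorlabda-7,9(11)-dien-7-yl acetate | C=C1C(C)=C(OC(C)=O)C[C@H]2C(C)(C)CCC[C@]12C | intermediate
8 | 2-bromoprop-2-en-1-ol | OCC(Br)=C | starting material
9 | ethynyltrimethylsilane | C#C[Si](C)(C)C | starting material
10 | 2-methylidene-4-(trimethylsilyl)but-3-yn-1-ol | OCC(=C)C#C[Si](C)(C)C | intermediate
11 | (R)-{2-[(trimethylsilyl)ethynyl]oxiran-2-yl}methanol | C1[C@](CO)(C#C[Si](C)(C)C)O1 | intermediate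
12 | (S)-tert-butyldimethyl({2-[(trimethylsilyl)ethynyl]oxiran-2-yl}methoxy)silane | C1[C@](CO[Si](C)(C)C(C)(C)C)(C#C[Si](C)(C)C)O1 | intermediate
13 | (R)-1-[(tert-butyldimethylsilyl)oxy]-2-(iodomethyl)-4-(trimethylsilyl)but-3-yn-2-ol | IC[C@](CO[Si](C)(C)C(C)(C)C)(C#C[Si](C)(C)C)O | intermediate
14 | primary C12 radical from 13 (not isolated) | [CH2][C@](CO[Si](C)(C)C(C)(C)C)(C#C[Si](C)(C)C)O | intermediate
15 | 1-acetoxyallyl radical C7–C8–C9 formed by addition of 14 to C11 of 7 (not isolated) | CC1=C(OC(C)=O)C[C@H]2C(C)(C)CCC[C@]2(C)[C]1CC[C@](CO[Si](C)(C)C(C)(C)C)(C#C[Si](C)(C)C)O | intermediate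
16 | 1-acetoxyallyl cation from 15, iodide counter-ion (not isolated) | CC1=C(OC(C)=O)C[C@H]2C(C)(C)CCC[C@]2(C)[C+]1CC[C@](CO[Si](C)(C)C(C)(C)C)(C#C[Si](C)(C)C)O.[I-] | intermediate
17 | (13R)-16-[(tert-butyldimethylsilyl)oxy]-9α,13-epoxy-15-(trimethylsilyl)labd-7-en-14-yn-7-yl acetate | CC1=C(OC(C)=O)C[C@H]2C(C)(C)CCC[C@]2(C)[C@@]13CC[C@](CO[Si](C)(C)C(C)(C)C)(C#C[Si](C)(C)C)O3 | intermediate
18 | (13R)-16-[(tert-butyldimethylsilyl)oxy]-7α,8α:9α,13-diepoxy-15-(trimethylsilyl)labd-14-yn-7β-yl acetate | C[C@]12O[C@]2(OC(C)=O)C[C@H]3C(C)(C)CCC[C@]3(C)[C@@]14CC[C@](CO[Si](C)(C)C(C)(C)C)(C#C[Si](C)(C)C)O4 | intermediate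
19 | (13R)-16-[(tert-butyldimethylsilyl)oxy]-9α,13-epoxy-7-oxo-15-(trimethylsilyl)labd-14-yn-8β-yl acetate | CC(=O)O[C@@]1(C)C(=O)C[C@H]2C(C)(C)CCC[C@]2(C)[C@@]13CC[C@](CO[Si](C)(C)C(C)(C)C)(C#C[Si](C)(C)C)O3 | intermediate
20 | (13R)-9α,13-epoxy-16-hydroxy-7-oxolabd-14-yn-8β-yl acetate | CC(=O)O[C@@]1(C)C(=O)C[C@H]2C(C)(C)CCC[C@]2(C)[C@@]13CC[C@](CO)(C#C)O3 | intermediate
21 | (13R)-9α,13:15,16-diepoxy-7-oxolabd-14-en-8β-yl acetate | CC(=O)O[C@@]1(C)C(=O)C[C@H]2C(C)(C)CCC[C@]2(C)[C@@]12CC[C@]1(C=COC1)O2 | target

Total steps: 13. Longest linear sequence: 9 steps (steps 1–4 and 9–13).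

**Steps most likely to fail**

Step 9. Electron transfer to the unactivated C–I bond may be slow, and the acetoxyallyl cation may lose its acetyl group to iodide before the hindered tertiary hydroxyl closes the ring. The fallback sets out from 7 (with epoxide 12 as the second component) and comes back at 17, using known reaction types only. γ-Bromination of the dienyl acetate 7 with NBS in buffered aqueous acetone should give 11-bromo-12,13,14,15,16-pentanorlabd-8-en-7-one F1. PhSO2Na in DMF should displace the allylic bromide to give 11-(phenylsulfonyl)-12,13,14,15,16-pentanorlabd-8-en-7-one F2. Deprotonated F2 (NaH, DMF, 60 °C) should open epoxide 12 at its CH2 group to give the hydroxy sulfone F3, which rests in the basic medium as its C11-stabilised anion and therefore cannot cyclise early. SmI2 in THF/MeOH should remove the sulfonyl group vinylogously to give the hydroxy enone F4, which is also what the key step would leave if deacetylation beat ring closure. KHMDS then Ac2O should close the ether by 5-exo-trig oxa-Michael addition of the C13 alkoxide to C9 from the α face and trap the C7 enolate as enol acetate 17.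

Step 13. The hindered alkynol may not enter the vinylidene pathway, the catalyst may die, or the acid-labile enol ether may decompose on isolation. The fallback sets out from 20 and comes back at 21. Anti-Markovnikov hydration of the terminal alkyne by hydroboration with disiamylborane and buffered oxidation (NaBO3) should give the C15 aldehyde in its closed form, the lactol (13R)-9α,13:15,16-diepoxy-15-hydroxy-7-oxolabdan-8β-yl acetate F5 (C15 epimer mixture). MsCl and Et3N in CH2Cl2 should then dehydrate F5 to the enol ether 21, as in glycal formation from 2-deoxy lactols.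

Step 4. Deprotonation may occur toward C6 (cross-conjugated enolate), or the dienolate may be acylated on C8 instead of oxygen. The fallback sets out from 3 and comes back at 7. After saponification as in step 3, acid 4 is liberated at 0 °C and warmed in toluene without added acid or base, so that the dienol ketonises kinetically at C8 and gives the deconjugated ketone 12,13,14,15,16-pentanorlabd-9(11)-en-7-one F6 (either C8 epimer serves). Soft enolisation with Ac2O, Et3N and DMAP should then remove only the doubly activated H8 and give 7.

**Further compounds**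

F1 | step 9 | 11-bromo-12,13,14,15,16-pentanorlabd-8-en-7-one | BrCC1=C(C)C(=O)C[C@H]2C(C)(C)CCC[C@]12C
F2 | step 9 | 11-(phenylsulfonyl)-12,13,14,15,16-pentanorlabd-8-en-7-one | O=S(=O)(CC1=C(C)C(=O)C[C@H]2C(C)(C)CCC[C@]12C)c1ccccc1
F3 | step 9 | (13R)-16-[(tert-butyldimethylsilyl)oxy]-13-hydroxy-11-(phenylsulfonyl)-15-(trimethylsilyl)labd-8-en-14-yn-7-one (C11 epimer mixture) | O=S(=O)(C(C[C@](CO[Si](C)(C)C(C)(C)C)(C#C[Si](C)(C)C)O)C1=C(C)C(=O)C[C@H]2C(C)(C)CCC[C@]12C)c1ccccc1
F4 | step 9 | (13R)-16-[(tert-butyldimethylsilyl)oxy]-13-hydroxy-15-(trimethylsilyl)labd-8-en-14-yn-7-one | C(C[C@](CO[Si](C)(C)C(C)(C)C)(C#C[Si](C)(C)C)O)C1=C(C)C(=O)C[C@H]2C(C)(C)CCC[C@]12C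
F5 | step 13 | (13R)-9α,13:15,16-diepoxy-15-hydroxy-7-oxolabdan-8β-yl acetate (C15 epimer mixture) | CC(=O)O[C@@]1(C)C(=O)C[C@H]2C(C)(C)CCC[C@]2(C)[C@@]12CC[C@]1(CC(O)OC1)O2
F6 | step 4 | 12,13,14,15,16-pentanorlabd-9(11)-en-7-one (C8 epimer mixture) | C=C1C(C)C(=O)C[C@H]2C(C)(C)CCC[C@]12C
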